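**Remarks on the chemistry**

- Locants: C7–C8–C9 is the guaiacyl-side chain and C7'–C8'–C9' the catechol-side chain; O7, O9 and O9' are the oxygens on C7, C9 and C9', and O9 is the ring oxygen. ArG = 4-benzyloxy-3-methoxyphenyl; ArC = 3,4-bis(benzyloxy)phenyl.
- Descriptor at C8 of the dihydrofurans: in 15–17 the ring carbon C3 (= C8) is (R), because C7 (O,C,H) > C2 (O,H,H) > C4 (C,C,H) > H. An (S) label at that centre would denote the C8 epimer, which cannot lead to the target; the SMILES of 16 is the (R,R) compound.
- Assumption: the MgCl2-catalysed anti-aldol follows its normal course through the chelated Z-enolate, with the aldehyde on the face away from the auxiliary benzyl group, so the (R)-auxiliary 2 should give the (3S,4R) adduct 7.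

## Structural features

The target is a 2,3,4-trisubstituted tetrahydrofuran (ring atoms O9, C7', C8', C8, C9). C7' carries the catechol ring, C8' the C9' hydroxymethyl group, and C8 an exocyclic secondary carbinol C7 bonded to the guaiacyl ring. The four stereocentres C7–C8–C8'–C7' are contiguous (7R, 8R, 8'R, 7'S): the C7 arm and C9' are cis on the ring, C9' and the C7' aryl group are trans, and C7 lies outside the ring. Both benzylic C–O bonds (C7–O7 and C7'–O9) sit para to an oxygen substituent, so they ionise under acid (epimerisation, quinone-methide chemistry) and are open to hydrogenolysis. The free catechol is oxidation-sensitive, and C8' epimerises whenever C9' is a free aldehyde. The real difficulty is the 8,8'-cis placement of two branched substituents next to a trans aryl group, together with an exocyclic carbinol centre that no ring holds. The key step uses the fact that O7 is homoallylic to a C7'=C8' double bond in the ring, and that both C9' and the C7' hydrogen lie on the ring face that carries the C7 arm. A syn addition of hydrogen and a formyl carbon delivered from O7 therefore sets C8' and C7' together, and O7 then captures C9' as a cis-fused lactol (a 3,7-dioxabicyclo[3.3.0]octane).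

## Logic of the disconnections

22 ⇒ 21. The three phenolic O–H bonds are traced back to O–CH2Ph bonds. Free phenols and a catechol would be oxidised, would consume organolithium and could bind rhodium, whereas benzyl ethers survive every step up to 21. The gain is a robust, neutral substrate. The demand is a final hydrogenolysis that stops before the two benzylic C–O bonds of the skeleton are touched.

21 ⇒ 20. The O9'–H and O7–H bonds are folded into one O7–C9' acetal bond, raising C9' to the aldehyde level. 20 is the form in which C8' cannot epimerise, because only the cis-fused bicycle can close. The demand is a hydride reduction through the open form 19 that is faster than enolisation.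

20 ⇒ 16. The C8'–C9' bond, the C7'–H bond and the O7–C9' bond are cut. This removes one ring, one skeletal bond and the two ring stereocentres C8' and C7', leaving a planar enol ether and only C7 and C8 to be made beforehand. The forward step must add H and CHO syn, on the face of the C7 arm, with the carbon at C8'.

16 ⇒ 15 ⇒ 13. O7–H is traced to O7–Si, then the enol-ether bond O9–C7' is cut by formal addition of water across C7'=C8'. This gives an open γ-hydroxy aryl ketone. The demand is that only O9 is free during ring closure, since O7 could close a five-membered enol ether of its own; for the same reason O7 is released only in the step before the key step.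

13 ⇒ 10 + 11. The C7'–aryl bond is cut, giving a lactone whose acyl carbon is C7' and whose ring oxygen is already O9, plus the aryl bromide (through 12). The gain is convergence and a shorter precursor synthesis: a single addition produces the hydroxy ketone, without separate protection of O9, conversion of the acyl carbon to an N-methoxy-N-methylamide, or a later unmasking. The demand is that the organolithium adds only once.

10 ⇒ 9 ⇒ 7. O7–Si is traced to O7–H, then the lactone bond O9–C7' is cut and C9 is raised to the acyl oxidation level (through 8). This gives an aldol adduct in which C9 is the auxiliary-bound carbonyl and C7' a methyl ester. The demands are a reduction that distinguishes the imide from the ester, and ring closure at the primary O9 instead of the secondary O7.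

7 ⇒ 4 + 5. The C7–C8 bond is cut. This is the only disconnection that makes both C7 and C8, and it leads to an achiral aldehyde and a succinate imide. The demand is anti relative configuration with absolute control, which calls for the MgCl2-catalysed anti-aldol with auxiliary 2.

4 ⇒ 1 + 2. The N–acyl bond is cut, leaving two commercial compounds. The demand is acylation at the free acid terminus of 1 only.

## Other disconnections considered

Alternative 1: The cut is the C8–C8' ring bond, which opens the tetrahydrofuran to the acyclic ether A1. A1 is an N-acyloxyphthalimide whose C9–O–C7' ether already carries the (S)-configured C7' and an (E)-vinylboronate.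

- Forward step: single-electron reduction of A1 (for example Ru(bpy)3Cl2, a Hantzsch ester and visible light) would expel CO2 and phthalimide. The secondary C8 radical would close 5-exo-trig onto the boron-bearing alkene, and hydrogen-atom transfer to the α-boryl radical would give A2. C–B oxidation, desilylation and debenzylation would follow.
- In its favour: decarboxylative radical generation and radical addition to vinylboronates are established reaction types, so on precedent this key step is the stronger of the two. A chair-like 5-exo transition state with the C7 arm and the C7' aryl group pseudo-equatorial leads to the required 8,8'-cis, 7',8'-trans pattern. C8 may be a mixture in A1 because it becomes planar, a convergence the chosen plan does not have. C9' arrives as a C–B bond that cannot epimerise.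
- Against it: the two ring centres would be set by the conformational preference of a flexible transition state, not by a stereospecific event, and the neighbouring C7 centre may reinforce or oppose that preference. A1 needs an ether between a primary carbon and a benzylic, allylic secondary carbinol, a vinylboronate, and a β-silyloxy active ester liable to β-elimination, so it must be assembled from two enantioenriched fragments.
- Comparison: both plans create one C–C bond at C8' and two stereocentres in the key step (equal). The alternative closes the final tetrahydrofuran itself, whereas the chosen plan closes a temporary lactol ring. It trades tether-enforced syn addition for substrate-controlled radical diastereoselection. It needs three operations after the key step against two, and a longer approach to its precursor, so the chosen plan should be shorter overall.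

Alternative 2: The cuts are C7–C8 and C8'–C9', which remove a four-membered ring from cyclobutanone A5 and lead to the (S)-dihydrofuran A3 and the arylketene A4.

- Locants of A5: A5 is a 7-endo-aryl-4-exo-aryl-3-oxabicyclo[3.2.0]heptan-6-one. The carbonyl C6 is bonded to the bridgehead C5 (= C8'), which also carries C4 (= C7'). A 2-aryl locant would describe the regioisomer from the opposite ketene orientation.
- Forward step: A4, generated in situ, would add suprafacially to the C8=C8' bond of A3 on the face anti to the C7' aryl group, with the ketene aryl group endo. Baeyer–Villiger oxidation with migration of the benzylic C7 would give lactone A6, and LiAlH4 would reduce A6 to 21, where the route rejoins the chosen endgame.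
- In its favour: two C–C bonds and three stereocentres (C7, C8, C8') from the single centre C7' in one step, which is more than the chosen key step achieves. The endo preference of the larger ketene substituent accounts for C7, and ring fusion for the 8,8'-cis relation. The step count could be lower than that of the chosen plan.
- Against it: the C8=C8' bond of A3 is unactivated and electronically unbiased, so the orientation of the ketene rests only on a remote steric effect. Monoarylketenes dimerise and add sluggishly to such alkenes, and Lewis-acid promotion tends to change the endo/exo outcome. The Baeyer–Villiger step must choose between two secondary migrating carbons in the presence of electron-rich arenes. A3 needs its own asymmetric synthesis, and its C7' centre is benzylic, allylic and α to oxygen, so it is prone to isomerisation to the conjugated enol ether or to aromatisation.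
- Comparison: the alternative is better in bonds and stereocentres formed per step and equal in the endgame (both pass through 21). It is weaker in the number of independent selectivities (regiochemistry, endo/exo, migration) that must all fall the right way, against one tether-enforced addition. It is better in step economy only if those selectivities hold.

Alternative 3: The cuts are O9–C7' and C8–C8', which reduce A9 to the arylidene malonate A7 and the racemic vinyl epoxide A8.

- Forward step: Pd2(dba)3 with a chiral diphosphine would ionise A8 to a zwitterionic allyl complex of divalent palladium. The alkoxide would add to A7, and the malonate carbon would attack the substituted allyl terminus, giving the 2,4-trans tetrahydrofuran A9 with C7' and C8 set by the catalyst from a racemate.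
- In its favour: a catalytic, enantioselective, convergent ring synthesis from two simple components with no stoichiometric auxiliary. On step economy and on the source of chirality it is better than the chosen plan, and the overall count could fall to about eight steps.
- Against it: C8' is made as a non-stereogenic diester carbon. It would have to be set later by dealkoxycarbonylation and protonation (cis to the C8 substituent, trans to the aryl group), which is governed only by a modest thermodynamic or kinetic bias. The vinyl group has one carbon too many, so it must be cleaved oxidatively and the guaiacyl ring added to an epimerisable α-branched aldehyde, with C7 left to 1,2-induction next to coordinating esters.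
- Comparison: the alternative builds the ring and two C–X/C–C bonds in one step, against one C–C bond and a temporary ring in the chosen plan. It relies on catalyst control for C7'/C8 and on substrate control for C8' and C7. The chosen plan sets C7/C8 with a dependable auxiliary aldol and C8'/C7' in one stereospecific event. The alternative is shorter; the chosen plan has fewer stereocentres left to substrate control.

Key step: step 8

## Route

Step 1
Reactants: 1 monomethyl succinate; 2 (R)-4-benzyl-2-oxazolidinone
Product: 4 methyl 4-[(4R)-4-benzyl-2-oxooxazolidin-3-yl]-4-oxobutanoate, via mixed pivalic anhydride 3 (not isolated)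
Conditions: PivCl, Et3N, THF, −20 °C; then LiCl, 2, −20 °C to rt
Reagents that add atoms: none
Why: N-acylation of the oxazolidinone through the mixed anhydride 3; LiCl/Et3N makes the carbamate nitrogen nucleophilic enough, and attack occurs at the unhindered succinyl carbonyl and not at the pivaloyl carbonyl.

Step 2
Reactants: 4 methyl 4-[(4R)-4-benzyl-2-oxooxazolidin-3-yl]-4-oxobutanoate; 5 4-benzyloxy-3-methoxybenzaldehyde
Product: 7 methyl (3S,4R)-3-[(4R)-4-benzyl-2-oxooxazolidine-3-carbonyl]-4-ArG-4-hydroxybutanoate, via trimethylsilyl ether 6 (not isolated)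
Conditions: MgCl2 (0.2 equiv), Et3N, Me3SiCl, EtOAc, rt; then citric acid, MeOH, 0 °C
Reagents that add atoms: none
Why: MgCl2-catalysed direct anti-aldol of an N-acyloxazolidinone: soft enolisation occurs only at the chelated imide, the Z-enolate is attacked by the non-enolisable aldehyde on the face away from the benzyl group in a boat-like closed transition state, and silylation of the aldolate to 6 turns the catalyst over. With the (R)-auxiliary this should set C8 (3S) and C7 (4R) in the anti relation; mild acidic methanolysis then frees 7 without ionising the electron-rich benzylic position.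

Step 3
Reactants: 7 methyl (3S,4R)-3-[(4R)-4-benzyl-2-oxooxazolidine-3-carbonyl]-4-ArG-4-hydroxybutanoate
Product: 9 (4R)-4-[(R)-ArG(hydroxy)methyl]oxolan-2-one, via diol ester 8 (not isolated)
Conditions: NaBH4, THF/H2O (4:1), 0 °C; aq citric acid; then DBU (0.1 equiv), MeOH (2 equiv), CH2Cl2, rt
Reagents that add atoms: none
Why: Reductive removal of the auxiliary: NaBH4 in wet THF reduces the activated exocyclic imide carbonyl much faster than the methyl ester, releasing 2 and diol ester 8, whose primary O9 closes onto the ester (5-exo-trig lactonisation). The base equilibration moves any acyl group held on the secondary O7 to the primary oxygen, because 9 is free of the cis-4,5 strain of the benzylic lactone; no stereocentre is acidic or β to a carbonyl at this stage.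

Step 4
Reactants: 9 (4R)-4-[(R)-ArG(hydroxy)methyl]oxolan-2-one
Product: 10 (4R)-4-[(R)-ArG(tert-butyldimethylsilyloxy)methyl]oxolan-2-one
Conditions: TBSOTf, 2,6-lutidine, CH2Cl2, −78 to 0 °C
Reagents that add atoms: tert-butyldimethylsilyl triflate, CC(C)(C)[Si](C)(C)OS(=O)(=O)C(F)(F)F
Why: Standard silylation of a hindered secondary alcohol; the bulky silyl ether blocks O7 so that only O9 can close the dihydrofuran later, and it tolerates organolithium and mild acid.

Step 5
Reactants: 10 (4R)-4-[(R)-ArG(tert-butyldimethylsilyloxy)methyl]oxolan-2-one; 11 4-bromo-1,2-bis(benzyloxy)benzene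
Product: 13 (3R,4R)-4-ArG-1-ArC-4-(tert-butyldimethylsilyloxy)-3-(hydroxymethyl)butan-1-one, via aryllithium 12 (not isolated)
Conditions: 11, n-BuLi, THF, −78 °C; then 10, −78 °C; AcOH quench at −78 °C
Reagents that add atoms: none
Why: Bromine–lithium exchange gives 12, which adds once to the lactone carbonyl (acyl substitution of a lactone by an organolithium); the lithium hemiketal alkoxide persists at −78 °C and gives the ketone only on protonation, so a second addition is avoided.

Step 6
Reactants: 13 (3R,4R)-4-ArG-1-ArC-4-(tert-butyldimethylsilyloxy)-3-(hydroxymethyl)butan-1-one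
Product: 15 (R)-ArG[(3R)-5-ArC-2,3-dihydrofuran-3-yl]methyl tert-butyldimethylsilyl ether, via cyclic hemiketal 14 (not isolated)
Conditions: PPTS (0.1 equiv), 4 Å MS, toluene, 80 °C; Et3N quench
Reagents that add atoms: none
Why: Acid-catalysed cyclodehydration of a γ-hydroxy aryl ketone: hemiketal 14 loses water through the aryl-stabilised oxocarbenium ion, and the only available α-proton (on C8') is removed, giving the C7'=C8' enol ether. PPTS is weak enough to leave the benzylic silyl ether and the C7 and C8 centres untouched.

Step 7
Reactants: 15 (R)-ArG[(3R)-5-ArC-2,3-dihydrofuran-3-yl]methyl tert-butyldimethylsilyl ether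
Product: 16 (R)-ArG[(3R)-5-ArC-2,3-dihydrofuran-3-yl]methanol
Conditions: Bu4NF, THF, 0 °C to rt
Reagents that add atoms: none
Why: Fluoride cleaves the Si–O bond under basic conditions that the acid-labile aryl enol ether tolerates; the homoallylic alcohol is released only now because traces of acid would add O7 across the enol ether.

Step 8
Reactants: 16 (R)-ArG[(3R)-5-ArC-2,3-dihydrofuran-3-yl]methanol
Product: 20 (3R,3aR,6S,6aS)-3-ArG-6-ArC-hexahydrofuro[3,4-c]furan-1-ol (cis-fused; both anomers at C1), via phosphinite 17 (not isolated), via formyl phosphinite 18 (not isolated), via hydroxy aldehyde 19 (not isolated)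
Conditions: Rh(acac)(CO)2 (5 mol%), Ph2POMe (20 mol%), CO/H2 (1:1, 40 bar), 4 Å MS, THF, 50 °C
Reagents that add atoms: carbon monoxide, [C-]#[O+]
Why: Proposed new method: O7 of 16 exchanges with Ph2POMe to give 17, whose phosphorus holds the monovalent rhodium hydride over the face of the C7'=C8' bond that carries the C7 arm; syn hydrorhodation through a six-membered chelate (Rh–P–O7–C7–C8–C8') places rhodium on C8' and hydrogen on C7', CO inserts into the Rh–C8' bond, hydrogenolysis of the acyl gives 18, and alcohol exchange frees 19 and returns the ligand. The closest known reaction type is the rhodium-catalysed hydroformylation of homoallylic alcohols steered by a catalytic, reversibly bound phosphinite, which gives γ-lactols from terminal and 1,2-disubstituted alkenes, together with the undirected hydroformylation of 2,3-dihydrofuran; a trisubstituted aryl enol ether is new for it. The lactol ring closes by 5-exo-trig addition of O7 to the C9' formyl group, possible only for the cis-fused bicycle, so it also protects C8' from epimerisation, and the anomeric centre is of no consequence. C8' is controlled by the tether, which reaches only the face syn to the C7 arm fixed by the (R) centre at C8; C7' is controlled by the stereospecific syn addition, hydrogen entering on the same face as rhodium so that the aryl group ends up trans to C9'. The step needs regioselectivity for C8' and a contra-steric facial choice: the first is secured by the chelate size and by the reluctance of rhodium to form and carbonylate a fully substituted benzylic alkyl at C7', the second by the covalent O–P tether, since an undirected catalyst would approach anti to the C8 substituent. β-Hydride loss towards C8 is geometrically excluded because the C8 hydrogen lies anti to rhodium, so that centre should stay intact.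

Step 9
Reactants: 20 (3R,3aR,6S,6aS)-3-ArG-6-ArC-hexahydrofuro[3,4-c]furan-1-ol
Product: 21 (R)-ArG[(3R,4R,5S)-5-ArC-4-(hydroxymethyl)oxolan-3-yl]methanol
Conditions: NaBH4, MeOH/THF, 0 °C
Reagents that add atoms: none
Why: Lactol reduction: 20 stands in ring–chain equilibrium with its open hydroxy aldehyde tautomer (compound 19, already met in step 8), and NaBH4 reduces this small equilibrium amount to the C9' primary alcohol while O7–H is released; hydride addition should outpace enolisation at C8'.

Step 10
Reactants: 21 (R)-ArG[(3R,4R,5S)-5-ArC-4-(hydroxymethyl)oxolan-3-yl]methanol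
Product: 22 target
Conditions: H2 (1 atm), 10% Pd/C, EtOAc, rt, stopped at full conversion
Reagents that add atoms: none
Why: Hydrogenolysis of three aryl benzyl ethers; the ArO–CH2Ph bonds, with phenoxide as leaving group, cleave much faster than the C7–O7 alcohol and the C7'–O9 ring ether under neutral, aprotic conditions, so all four stereocentres should be retained.

## Compound list

1 | monomethyl succinate (4-methoxy-4-oxobutanoic acid) | COC(=O)CCC(O)=O | starting material
2 | (R)-4-benzyl-2-oxazolidinone | O=C1N[C@H](Cc2ccccc2)CO1 | starting material
3 | 4-methoxy-4-oxobutanoic pivalic anhydride | COC(=O)CCC(=O)OC(=O)C(C)(C)C | intermediate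
4 | methyl 4-[(4R)-4-benzyl-2-oxooxazolidin-3-yl]-4-oxobutanoate | COC(=O)CCC(=O)N1[C@H](Cc2ccccc2)COC1=O | intermediate
5 | 4-benzyloxy-3-methoxybenzaldehyde | COc1cc(C=O)ccc1OCc1ccccc1 | starting material
6 | methyl (3S,4R)-3-[(4R)-4-benzyl-2-oxooxazolidine-3-carbonyl]-4-(4-benzyloxy-3-methoxyphenyl)-4-(trimethylsilyloxy)butanoate | COc1cc([C@H](O[Si](C)(C)C)[C@H](CC(=O)OC)C(=O)N2[C@H](Cc3ccccc3)COC2=O)ccc1OCc1ccccc1 | intermediate
7 | methyl (3S,4R)-3-[(4R)-4-benzyl-2-oxooxazolidine-3-carbonyl]-4-(4-benzyloxy-3-methoxyphenyl)-4-hydroxybutanoate | COc1cc([C@H](O)[C@H](CC(=O)OC)C(=O)N2[C@H](Cc3ccccc3)COC2=O)ccc1OCc1ccccc1 | intermediate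
8 | methyl (3R,4R)-4-(4-benzyloxy-3-methoxyphenyl)-4-hydroxy-3-(hydroxymethyl)butanoate | COc1cc([C@H](O)[C@@H](CO)CC(=O)OC)ccc1OCc1ccccc1 | intermediate
9 | (4R)-4-[(R)-(4-benzyloxy-3-methoxyphenyl)(hydroxy)methyl]oxolan-2-one | COc1cc([C@H](O)[C@H]2COC(=O)C2)ccc1OCc1ccccc1 | intermediate
10 | (4R)-4-[(R)-(4-benzyloxy-3-methoxyphenyl)(tert-butyldimethylsilyloxy)methyl]oxolan-2-one | COc1cc([C@H](O[Si](C)(C)C(C)(C)C)[C@H]2COC(=O)C2)ccc1OCc1ccccc1 | intermediate
11 | 4-bromo-1,2-bis(benzyloxy)benzene | Brc1ccc(OCc2ccccc2)c(OCc2ccccc2)c1 | starting material
12 | [3,4-bis(benzyloxy)phenyl]lithium | [Li]c1ccc(OCc2ccccc2)c(OCc2ccccc2)c1 | intermediate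
13 | (3R,4R)-4-(4-benzyloxy-3-methoxyphenyl)-1-[3,4-bis(benzyloxy)phenyl]-4-(tert-butyldimethylsilyloxy)-3-(hydroxymethyl)butan-1-one | COc1cc([C@H](O[Si](C)(C)C(C)(C)C)[C@@H](CO)CC(=O)c2ccc(OCc3ccccc3)c(OCc3ccccc3)c2)ccc1OCc1ccccc1 | intermediate
14 | (4R)-2-[3,4-bis(benzyloxy)phenyl]-4-[(R)-(4-benzyloxy-3-methoxyphenyl)(tert-butyldimethylsilyloxy)methyl]oxolan-2-ol (both configurations at C2) | COc1cc([C@H](O[Si](C)(C)C(C)(C)C)[C@H]2COC(O)(c3ccc(OCc4ccccc4)c(OCc4ccccc4)c3)C2)ccc1OCc1ccccc1 | intermediate
15 | tert-butyl{(R)-(4-benzyloxy-3-methoxyphenyl)[(3R)-5-[3,4-bis(benzyloxy)phenyl]-2,3-dihydrofuran-3-yl]methoxy}dimethylsilane | COc1cc([C@H](O[Si](C)(C)C(C)(C)C)[C@H]2COC(c3ccc(OCc4ccccc4)c(OCc4ccccc4)c3)=C2)ccc1OCc1ccccc1 | intermediate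
16 | (R)-(4-benzyloxy-3-methoxyphenyl)[(3R)-5-[3,4-bis(benzyloxy)phenyl]-2,3-dihydrofuran-3-yl]methanol | COc1cc([C@H](O)[C@H]2COC(c3ccc(OCc4ccccc4)c(OCc4ccccc4)c3)=C2)ccc1OCc1ccccc1 | intermediate
17 | (R)-(4-benzyloxy-3-methoxyphenyl)[(3R)-5-[3,4-bis(benzyloxy)phenyl]-2,3-dihydrofuran-3-yl]methyl diphenylphosphinite | COc1cc([C@H](OP(c2ccccc2)c2ccccc2)[C@H]2COC(c3ccc(OCc4ccccc4)c(OCc4ccccc4)c3)=C2)ccc1OCc1ccccc1 | intermediate
18 | (R)-(4-benzyloxy-3-methoxyphenyl)[(3R,4S,5S)-5-[3,4-bis(benzyloxy)phenyl]-4-formyloxolan-3-yl]methyl diphenylphosphinite | COc1cc([C@H](OP(c2ccccc2)c2ccccc2)[C@H]2CO[C@H](c3ccc(OCc4ccccc4)c(OCc4ccccc4)c3)[C@H]2C=O)ccc1OCc1ccccc1 | intermediate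
19 | (2S,3S,4R)-2-[3,4-bis(benzyloxy)phenyl]-4-[(R)-(4-benzyloxy-3-methoxyphenyl)(hydroxy)methyl]oxolane-3-carbaldehyde | COc1cc([C@H](O)[C@H]2CO[C@H](c3ccc(OCc4ccccc4)c(OCc4ccccc4)c3)[C@H]2C=O)ccc1OCc1ccccc1 | intermediate
20 | (3R,3aR,6S,6aS)-3-(4-benzyloxy-3-methoxyphenyl)-6-[3,4-bis(benzyloxy)phenyl]hexahydrofuro[3,4-c]furan-1-ol (cis-fused, both anomers at C1) | OC1O[C@@H](c2ccc(OCc3ccccc3)c(OC)c2)[C@H]2CO[C@H](c3ccc(OCc4ccccc4)c(OCc4ccccc4)c3)[C@@H]12 | intermediate
21 | (R)-(4-benzyloxy-3-methoxyphenyl)[(3R,4R,5S)-5-[3,4-bis(benzyloxy)phenyl]-4-(hydroxymethyl)oxolan-3-yl]methanol | COc1cc([C@H](O)[C@H]2CO[C@H](c3ccc(OCc4ccccc4)c(OCc4ccccc4)c3)[C@H]2CO)ccc1OCc1ccccc1 | intermediate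
22 | 4-[(2S,3R,4R)-4-[(R)-hydroxy(4-hydroxy-3-methoxyphenyl)methyl]-3-(hydroxymethyl)oxolan-2-yl]benzene-1,2-diol | COc1cc([C@H](O)[C@H]2CO[C@H](c3ccc(O)c(O)c3)[C@H]2CO)ccc1O | target

## Step count and least certain steps

Total step count: 10. Longest linear sequence: 10 steps (1 to 22); 2, 5 and 11 are commercial and enter at steps 1, 2 and 5.

Step 8 (key step, proposed new method). The most likely failure is that the trisubstituted, electron-rich double bond inserts into the Rh–H bond too slowly. An undirected background pathway (wrong face), plain hydrogenation, or acid-promoted addition of O7 across the enol ether would then take over, and facial selectivity would be poor. The fallback uses known lignan chemistry and sets out from 10, whose carbonyl carbon then serves as C9' instead of C7'. The lithium enolate of 10 (LiN(SiMe3)2, THF, −78 °C) is added to commercial 3,4-bis(benzyloxy)benzaldehyde; attack anti to the C4 substituent gives the trans-disubstituted aldol lactone F1 as a mixture at the new carbinol. LiAlH4 reduces it to the triol F2. A catalytic acid (camphorsulfonic acid, CH2Cl2, 0 °C) ionises the free benzylic C7' alcohol, and O9 closes the tetrahydrofuran with the aryl group trans to C9', giving the silyl ether F3; the less basic, bulkier silyl ether oxygen at C7 should ionise more slowly. Bu4NF then returns the route at 21. The trans lactone becomes the 8,8'-cis tetrahydrofuran because C7' and C9' exchange their ring and substituent roles at C8'.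

Step 2. The most likely failures are erosion of anti or facial selectivity with the ester-bearing imide, slow turnover with the electron-rich aldehyde, and retro-aldol during desilylation, any of which would deliver 9 contaminated with its C7 epimer. The fallback sets C7 by reagent control and sets out from 9 (as its C7 mixture). Dess–Martin oxidation under neutral conditions gives the aryl ketone F4, whose C8 centre is kept away from base. Corey–Bakshi–Shibata reduction (the (S)-methyl oxazaborolidine, BH3·SMe2, −20 °C), with the aryl group acting as the large substituent, should return the (7R) alcohol 9.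

Step 3. The most likely failures are over-reduction of the methyl ester or of the lactone, and incomplete acyl transfer from O7 to O9. The fallback changes the order of events and sets out from 7. Silylation (TBSOTf, 2,6-lutidine) gives the silyl ether F5. LiBH4 (THF, 1 equiv MeOH, 0 °C) then cleaves the auxiliary to the hydroxy ester F6, in which only O9 is free. F6 lactonises on work-up to 10, where the route is rejoined, so step 4 is not needed.

Step 5. The most likely failures are a second addition of 12, enolisation of the lactone, and silyl migration from O7 to the O9 alkoxide. The fallback sets out from 10. Me(MeO)NH·HCl and AlMe3 (CH2Cl2, 0 °C) open the lactone to the hydroxy amide F7. Et3SiCl and imidazole protect O9 as the bis-silyl ether F8. 12 adds to the N-methoxy-N-methylamide through a stable chelate to give the ketone F9. PPTS in MeOH then removes the primary triethylsilyl group selectively and returns the route at 13.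

Step 10. The most likely failure is hydrogenolysis running on into the benzylic C7–O7 and C7'–O9 bonds once the phenols are free. The fallback replaces catalytic hydrogenolysis by single-electron reductive debenzylation and runs from 21 directly to 22: lithium naphthalenide (LiC10H8, THF, −25 °C) after deprotonation of the two alcohols. The electron enters the unsubstituted phenyl ring of each benzyl group and expels a phenoxide, whereas the oxygenated rings, which become phenoxide-bearing, are poor electron acceptors, so the ring ether and the C7 alkoxide should survive.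

## Further compounds

F1 | step 8 | (3S,4R)-3-{[3,4-bis(benzyloxy)phenyl](hydroxy)methyl}-4-[(R)-(4-benzyloxy-3-methoxyphenyl)(tert-butyldimethylsilyloxy)methyl]oxolan-2-one (both configurations at the new carbinol) | COc1cc([C@H](O[Si](C)(C)C(C)(C)C)[C@H]2COC(=O)[C@@H]2C(O)c2ccc(OCc3ccccc3)c(OCc3ccccc3)c2)ccc1OCc1ccccc1
F2 | step 8 | (2R,3R,4R)-4-(4-benzyloxy-3-methoxyphenyl)-1-[3,4-bis(benzyloxy)phenyl]-4-(tert-butyldimethylsilyloxy)-2,3-bis(hydroxymethyl)butan-1-ol (both configurations at C1) | COc1cc([C@H](O[Si](C)(C)C(C)(C)C)[C@@H](CO)[C@H](CO)C(O)c2ccc(OCc3ccccc3)c(OCc3ccccc3)c2)ccc1OCc1ccccc1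
F3 | step 8 | [(2S,3R,4R)-4-[(R)-(4-benzyloxy-3-methoxyphenyl)(tert-butyldimethylsilyloxy)methyl]-2-[3,4-bis(benzyloxy)phenyl]oxolan-3-yl]methanol | COc1cc([C@H](O[Si](C)(C)C(C)(C)C)[C@H]2CO[C@H](c3ccc(OCc4ccccc4)c(OCc4ccccc4)c3)[C@H]2CO)ccc1OCc1ccccc1
F4 | step 2 | (4R)-4-(4-benzyloxy-3-methoxybenzoyl)oxolan-2-one | COc1cc(C(=O)[C@H]2COC(=O)C2)ccc1OCc1ccccc1
F5 | step 3 | methyl (3S,4R)-3-[(4R)-4-benzyl-2-oxooxazolidine-3-carbonyl]-4-(4-benzyloxy-3-methoxyphenyl)-4-(tert-butyldimethylsilyloxy)butanoate | COc1cc([C@H](O[Si](C)(C)C(C)(C)C)[C@H](CC(=O)OC)C(=O)N2[C@H](Cc3ccccc3)COC2=O)ccc1OCc1ccccc1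
F6 | step 3 | methyl (3R,4R)-4-(4-benzyloxy-3-methoxyphenyl)-4-(tert-butyldimethylsilyloxy)-3-(hydroxymethyl)butanoate | COc1cc([C@H](O[Si](C)(C)C(C)(C)C)[C@@H](CO)CC(=O)OC)ccc1OCc1ccccc1
F7 | step 5 | (3R,4R)-4-(4-benzyloxy-3-methoxyphenyl)-4-(tert-butyldimethylsilyloxy)-3-(hydroxymethyl)-N-methoxy-N-methylbutanamide | COc1cc([C@H](O[Si](C)(C)C(C)(C)C)[C@@H](CO)CC(=O)N(C)OC)ccc1OCc1ccccc1
F8 | step 5 | (3R,4R)-4-(4-benzyloxy-3-methoxyphenyl)-4-(tert-butyldimethylsilyloxy)-N-methoxy-N-methyl-3-[(triethylsilyloxy)methyl]butanamide | COc1cc([C@H](O[Si](C)(C)C(C)(C)C)[C@@H](CO[Si](CC)(CC)CC)CC(=O)N(C)OC)ccc1OCc1ccccc1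
F9 | step 5 | (3R,4R)-4-(4-benzyloxy-3-methoxyphenyl)-1-[3,4-bis(benzyloxy)phenyl]-4-(tert-butyldimethylsilyloxy)-3-[(triethylsilyloxy)methyl]butan-1-one | COc1cc([C@H](O[Si](C)(C)C(C)(C)C)[C@@H](CO[Si](CC)(CC)CC)CC(=O)c2ccc(OCc3ccccc3)c(OCc3ccccc3)c2)ccc1OCc1ccccc1
F0 | step 10 | none | none
A1 | alternative 1 | 1,3-dioxoisoindolin-2-yl (3R)-3-(4-benzyloxy-3-methoxyphenyl)-2-({[(1S,2E)-1-[3,4-bis(benzyloxy)phenyl]-3-(4,4,5,5-tetramethyl-1,3,2-dioxaborolan-2-yl)prop-2-en-1-yl]oxy}methyl)-3-(tert-butyldimethylsilyloxy)propanoate (both configurations at C2) | COc1cc([C@H](O[Si](C)(C)C(C)(C)C)C(CO[C@H](c2ccc(OCc3ccccc3)c(OCc3ccccc3)c2)/C=C/B2OC(C)(C)C(C)(C)O2)C(=O)ON2C(=O)c3ccccc3C2=O)ccc1OCc1ccccc1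
A2 | alternative 1 | tert-butyl{(R)-(4-benzyloxy-3-methoxyphenyl)[(3R,4S,5S)-5-[3,4-bis(benzyloxy)phenyl]-4-[(4,4,5,5-tetramethyl-1,3,2-dioxaborolan-2-yl)methyl]oxolan-3-yl]methoxy}dimethylsilane | COc1cc([C@H](O[Si](C)(C)C(C)(C)C)[C@H]2CO[C@H](c3ccc(OCc4ccccc4)c(OCc4ccccc4)c3)[C@H]2CB2OC(C)(C)C(C)(C)O2)ccc1OCc1ccccc1
A3 | alternative 2 | (2S)-2-[3,4-bis(benzyloxy)phenyl]-2,5-dihydrofuran | C1=C[C@@H](c2ccc(OCc3ccccc3)c(OCc3ccccc3)c2)OC1
A4 | alternative 2 | (4-benzyloxy-3-methoxyphenyl)ketene | COc1cc(C=C=O)ccc1OCc1ccccc1
A5 | alternative 2 | 7-endo-(4-benzyloxy-3-methoxyphenyl)-4-exo-[3,4-bis(benzyloxy)phenyl]-3-oxabicyclo[3.2.0]heptan-6-one, configured at C7, C8, C8' and C7' as in 20 | O=C1[C@@H](c2ccc(OCc3ccccc3)c(OC)c2)[C@H]2CO[C@H](c3ccc(OCc4ccccc4)c(OCc4ccccc4)c3)[C@@H]12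
A6 | alternative 2 | (3R,3aR,6S,6aS)-3-(4-benzyloxy-3-methoxyphenyl)-6-[3,4-bis(benzyloxy)phenyl]tetrahydro-1H,3H-furo[3,4-c]furan-1-one | O=C1O[C@@H](c2ccc(OCc3ccccc3)c(OC)c2)[C@H]2CO[C@H](c3ccc(OCc4ccccc4)c(OCc4ccccc4)c3)[C@@H]12
A7 | alternative 3 | dimethyl 2-[3,4-bis(benzyloxy)benzylidene]malonate | COC(=O)C(=Cc1ccc(OCc2ccccc2)c(OCc2ccccc2)c1)C(=O)OC
A8 | alternative 3 | 2-vinyloxirane (racemic) | C=CC1CO1
A9 | alternative 3 | dimethyl 2-[3,4-bis(benzyloxy)phenyl]-4-vinyloxolane-3,3-dicarboxylate, 2,4-trans, configured at C7' and C8 as in the target | C=C[C@H]1CO[C@H](c2ccc(OCc3ccccc3)c(OCc3ccccc3)c2)C1(C(=O)OC)C(=O)OC
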